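In a one-step world coupling partner enters product and nothing else, so the 1.25 M charged in this flask, more than the 1.00 M of both substrates, covers them.

common to all: coupling partner 1.25 M; temperature 40 °C
- epsilon: left-handed substrate 0.50 M; right-handed substrate 0.50 M; the very flask that is asked about, followed so far
- eta: left-handed substrate 0.25 M; right-handed substrate 0.25 M; run made earlier
- flask: left-handed substrate 0.50 M; right-handed substrate 0.50 M; time 6.0 h

- epsilon (time / min: left-handed product / %, left-handed substrate / %): 50.0: 22.7, 31.9; 90.0: 25.1, 31.3; 150: 25.6, 30.3; 180: 25.3, 29.5; 240: 26.0, 30.2; 300: 26.5, 29.7; 360: 25.8, 30.6
- eta (time / min: left-handed product / %, left-handed substrate / %): 3.00: 6.6, 43.5; 8.00: 11.9, 38.7; 15.0: 17.8, 35.1; 25.0: 20.2, 34.0; 30.0: 22.4, 32.6; 40.0: 23.9, 30.8; 60.0: 26.1, 29.5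

(readings scatter by 0.5 percentage points)

- left-handed product, in percent of the left-handed substrate and right-handed substrate together first charged, at 6.0 h
- what to do for the largest gain in left-handed product; "none" if nothing gains more than 2 percentage points (spring / winter / midnight / summer / none)
- left-handed product present, with what was taken out counted in, in percent of the left-handed substrate and right-handed substrate together first charged, after spring
- left-handed product present, with what was taken out counted in, in percent of the left-handed substrate and right-handed substrate together first charged, after midnight

- coupling partner is single-handed; left-handed substrate and right-handed substrate are mirror images of each other, charged as a racemate, each of them at the stated concentration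
- left-handed product that was removed still counts
- the numbers in the tables scatter by 0.5 percentage points (one standard deviation)
- the earlier runs do not show what temperature does; that part of a forecast is a guess
- additions bring no volume worth counting
- the handed part of coupling partner does not stay in what it makes, so the products of the two hands are mirror images too

- spring: change nothing and wait 6.0 h more
- winter: at 6.0 h take out 90% of the left-handed product then present, then wait 6.0 h
- midnight: at 6.0 h raise the temperature by 20 K, then wait 6.0 h
- summer: at 6.0 h add coupling partner, 50.0% of the amount charged, then wait 6.0 h

The epsilon run, which is this flask so far, instead stays flat from 90.0 min. Its left-handed product plus left-handed substrate reads 56.4%, more than the half charged as left-handed substrate, so substrate changes hand, and I take the two hands as equal. From the last 3 epsilon readings, left-handed substrate averages 30.2% and left-handed product 26.1%. I read left-handed product's share of the substrate consumed in the epsilon run as 0.658.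

I define the exposure, a pseudo-first-order integral, as the logarithm of charged over free substrate:

E = 0.505

I replace both hands by one mean rate and assume partner also destroys itself at the square of its concentration. With r as partner charge over substrate charge, the partner balance then gives:

E = ln(1 + m·r)/m

Epsilon, with r = 1.25, solves this to 3.16 for m, the self-loss number: partner's loss to itself against its loss to substrate at equal concentrations, less one.

The number m needs r beside it, because the eta run's exposure at 60.0 min, 0.528, already stands above epsilon's, with left-handed product still climbing from 23.9% to 26.1%.

For summer, I reckon:

r = 1.04, gain = 15 percentage points

That gain is more than the margin of 2 points.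

The forecast gives 25.9%, 26% after spring, 26.2% after midnight and summer as best, with fresh partner reaching about 34 to 35, against my 41.1%. Its ground for the flat stretch: “Nothing then moves for hours, with no reverse reaction visible.”

The flask gives 26.1% at 6.0 h, and summer gains 15 points, while spring gains 0 points, winter 0 points and midnight 0 points.

    left-handed substrate ⇌ right-handed substrate (k = 0.00182 /s, Ea = 100 kJ/mol)
    2 coupling partner → homo dimer (k = 0.00129 /M/s, Ea = 54.0 kJ/mol)
    coupling partner + left-handed substrate → left-handed product (k = 8.27 × 10⁻⁴ /M/s, Ea = 79.0 kJ/mol)
    coupling partner + right-handed substrate → right-handed product (k = 4.15 × 10⁻⁴ /M/s, Ea = 70.0 kJ/mol)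
    (constants at 40 °C)

For this flask the answer to "now" has moved by 5 points at the nearest coupling partner charges, 0.753 M and 2.12 M. Put on the eta run, with r = 2.50, the self-loss number gives left-handed product 32.9%, and the eta run left to 6.0 h holds 32.6%.

The numbers in the tables were computed on assumed constants, and the scatter is random.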